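Remark (assumption): 2,2,6-trimethyl-4H-1,3-dioxin-4-one and hexadecanedioic acid monomethyl ester are taken as purchasable; the target has no stereocentre and no configured double bond, so only constitution has to be controlled.

## Structural features

Target 11 is an achiral, monocyclic 1,4-benzoquinone. Ring carbons C1 and C4 are the carbonyls, C2 carries the methoxy group, C6 carries an unbranched (CH2)14CO2H chain, and C3 and C5 carry hydrogen. The methoxy group and the chain are therefore meta to each other and flank the same carbonyl (C1), while C4 lies between two CH groups. The fragile part is the methoxyquinone, a vinylogous ester and Michael acceptor that does not tolerate hydroxide, amines, thiolates, carbanions or reducing agents, so it has to be formed last. The terminal carboxylic acid only needs a mask while carbanions are in use. The real difficulty is the arene behind the quinone: oxygen on C2 and C4 and carbon on C6 are all mutually meta, a pattern that electrophilic substitution of a resorcinol ether cannot deliver at C6. In addition, the C2 oxygen (methyl ether) must be told apart from the C4 oxygen (carbonyl), and these two are equivalent in any symmetrical 5-alkylresorcinol. This pattern is the signature of an alkylresorcinol polyketide: C6, C4 and C2 are the former carbonyl carbons of a tetraketide whose starter unit is a C16 α,ω-diacid, with C6 the starter carbonyl carbon itself. The key step exploits this by forming the C5–C6 ring bond, and with it the whole carbocycle, from an open chain in which the oxygens destined for C2 and C4 are already different.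

## Logic of the disconnections

11 to 10. The C1=O bond of 11 (at the ring carbon between the methoxy-bearing and the chain-bearing carbons) is cut and the ring is taken back to the phenol oxidation level. The cut is made here because the quinone is the one group that no earlier step would tolerate. The gain is that 10 is a plain 3,5-disubstituted phenol that tolerates base. The demand on the forward step is oxidation at the para carbon of 10, which is flanked on both sides, in preference to the two ortho carbons, in the presence of a free carboxylic acid.

10 to 8 (through 9). The C–H bond of 10 at the ring carbon between the hydroxyl-bearing and the chain-bearing carbons is traced back to a C–CO2H bond in 9. In 8 that carboxyl and the neighbouring phenol oxygen are tied together as an acetonide and the chain acid is a methyl ester. The carboxyl is the natural end of the polyketide chain, and its acetonide is what distinguishes the two ring oxygens. The gain is that one hydrolytic operation removes all three masks. The demand is that hydrolysis and protodecarboxylation leave the aryl methyl ether untouched.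

8 to 7. The O–CH3 bond is cut. Because 7 has a single free phenol, the forward methylation needs no regiocontrol; the only demand is that the lactone-type acetonide survives mild base.

7 to 5 (through 6), the key disconnection. The ring bond between C4a and C5 of 7 (C5–C6 of 11) is cut by retro-dehydration to 6 and retro-aldol. In one sentence: the six-membered carbocycle is closed and aromatised by an intramolecular aldol condensation of the open-chain masked tetraketide 5. The gain is the largest of the route: a trisubstituted arene with differentiated oxygens becomes a linear chain with carbonyls on alternate carbons, and no aromatic starting material is needed. The demand is that closure follows the aldol mode (dioxinone C5 onto the C16 ketone) and not the Claisen mode or O-cyclisation. This is why the chain terminus is kept as a dioxinone rather than a free ester, at the cost of one step.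

5 to 2 and 3 (through 4). The C16–C17 bond of 5 is cut in a Claisen sense. This separates the starter unit 3, which supplies all sixteen chain carbons and the ester mask, from the triketide equivalent 2. The demand is that the dianion of 2 reacts at its terminal carbon, and that 4 reacts at its imidazolide and not at its methyl ester.

2 to 1. The bond between the acetyl carbonyl carbon and the methylene on C6 of the dioxinone ring is cut, leading to 1 and an acetyl cation equivalent. The demand is C-acylation at the γ-carbon of the dienolate of 1.

## Other disconnections considered

Alternative 1: the first cut that comes to mind is the benzylic C–C bond between a bought arene and the chain. Forward, Wittig olefination of 3,5-dimethoxybenzaldehyde A1 with the ylide of (13-carboxytridecyl)triphenylphosphonium bromide A2, then hydrogenation over Pd/C, would give 15-(3,5-dimethoxyphenyl)pentadecanoic acid A3. Mono-demethylation with NaSEt would give 10, and oxidation would give 11. The chosen plan is preferred for three reasons: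
- Buying the ring creates the problem of two equivalent oxygens, which then has to be solved by a forcing thiolate demethylation that must stop after one ether.
- A2 is not a stock compound and has to be assembled from a C14 ω-bromo acid, so the step count is no lower.
- The disconnection is the default one and leaves the ring pattern unaddressed.

Alternative 2: the same ring–chain bond could be formed on the quinone itself by a silver-catalysed decarboxylative radical (Minisci-type) C–H alkylation of 2-methoxy-1,4-benzoquinone A4 with hexadecanedioic acid A5 (AgNO3, (NH4)2S2O8, MeCN/H2O). This is a single step, but the innate regiochemistry argues against it. The C4 carbonyl of A4 is deactivated as a vinylogous ester, so the C1 carbonyl is the better acceptor and its β-carbon is C5. A nucleophilic alkyl radical should therefore add mainly at C5 and lead to 15-(4-methoxy-3,6-dioxocyclohexa-1,4-dien-1-yl)pentadecanoic acid A6, the 2,5-isomer, instead of the 2,6-pattern of 11. A5 also has two identical carboxyl groups, so double decarboxylation and bis-quinone formation should compete. The saving in steps does not outweigh a regiochemistry that runs against the target.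

Alternative 3: the quinone ring could be closed between a four-carbon and a two-carbon half. Forward, the lithium acetylide of methyl heptadec-16-ynoate A8 would add to 3-methoxycyclobut-3-ene-1,2-dione A7 to give racemic methyl 17-(1-hydroxy-2-methoxy-4-oxocyclobut-2-en-1-yl)heptadec-16-ynoate A9. Thermal ring opening to a vinylketene and ring closure (Moore rearrangement) would then give the quinone. The mechanism fixes the wrong isomer. The acetylide should add to the carbonyl of A7 that is not part of the vinylogous ester, so in A9 the methoxy-bearing carbon is next to the carbinol carbon. The rearrangement then places methoxy para to the chain and gives methyl 15-(4-methoxy-3,6-dioxocyclohexa-1,4-dien-1-yl)pentadecanoate A10. The 2,6-isomer would need addition to the deactivated carbonyl or methoxyethyne as the two-carbon partner, and A8 itself needs several steps. The chosen plan reaches the correct pattern from stock materials.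

Key step: step 3

## Route

Step 1
Reactants: 1 2,2,6-trimethyl-4H-1,3-dioxin-4-one
Product: 2 2,2-dimethyl-6-(2-oxopropyl)-4H-1,3-dioxin-4-one
Conditions: LiN(SiMe3)2 (2 equiv), 1 (2 equiv), THF, −78 °C; AcCl (1 equiv), −78 °C; aq. NH4Cl
Reagents that add atoms: acetyl chloride, CC(Cl)=O
Why: Vinylogous deprotonation of the C6 methyl group of 1 gives the lithium dienolate, which should be C-acylated at its γ-carbon by acetyl chloride (vinylogous Claisen-type acylation); the excess of dienolate absorbs the proton of the more acidic product 2.

Step 2
Reactants: 2 2,2-dimethyl-6-(2-oxopropyl)-4H-1,3-dioxin-4-one; 3 16-methoxy-16-oxohexadecanoic acid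
Product: 5 methyl 19-(2,2-dimethyl-4-oxo-4H-1,3-dioxin-6-yl)-16,18-dioxononadecanoate, via acyl imidazolide 4 (not isolated)
Conditions: 3, CDI, THF, rt (gives 4); separately 2, LiN(iPr)2 (4 equiv), THF, −78 °C; add 4, −78 to −40 °C; AcOH quench
Reagents that add atoms: 1,1'-carbonyldiimidazole, O=C(n1ccnc1)n1ccnc1 (its imidazol-1-yl group is carried by 4 only; no atom of it remains in 5)
Why: CDI turns acid 3 into acyl imidazolide 4 with loss of CO2 and imidazole; LiN(iPr)2 converts 2 into its 1,3-dianion (first the doubly activated CH2, then the terminal CH3), which should be acylated at the terminal carbon as in the γ-acylation of acetoacetate dianions (crossed Claisen condensation). The extra base covers the liberated imidazole and the acidic diketone product, and at −78 °C the imidazolide is far more electrophilic than the distal methyl ester.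

Step 3
Reactants: 5 methyl 19-(2,2-dimethyl-4-oxo-4H-1,3-dioxin-6-yl)-16,18-dioxononadecanoate
Product: 7 methyl 15-(7-hydroxy-2,2-dimethyl-4-oxo-4H-benzo[d][1,3]dioxin-5-yl)pentadecanoate, via aldol carbinol 6 (not isolated)
Conditions: Et3N, CH2Cl2, rt
Reagents that add atoms: none
Why: Et3N reversibly deprotonates the C19 methylene of 5 (between the C18 ketone and the dioxinone) to an extended dienolate whose α-carbon (dioxinone C5) adds to the C16 ketone, the carbonyl that carries the chain; this is the cyclisation mode of stilbene and alkylresorcinol synthases (polyketide C2 onto C7), and the closest laboratory reaction type is the base-mediated cycloaromatisation of diketo-dioxinones to isopropylidene-protected β-resorcylates. The carbocycle closes by a 6-(enolendo)-exo-trig aldol addition, a mode the ring-closure rules for enolates favour, to give carbinol 6. E1cB loss of the tertiary hydroxyl of 6 (the C6 hydrogens are α to the C7 ketone) and enolisation of that ketone follow, and the gain of aromaticity makes the sequence irreversible overall. No stereocentre has to be controlled: the carbinol carbon of 6 is formed racemic and is destroyed on dehydration. The selectivity needed is aldol closure onto C16 rather than Claisen-type closure of C17 onto the dioxinone carbonyl (the chalcone-synthase mode, which would give an acylphloroglucinol) or O-cyclisation to a 4-pyranone. The dioxinone should secure it, because its carbonyl is a vinylogous carbonate and a poor electrophile while its C5 is a nucleophilic enol-ether carbon, and because a weak amine base without acid does not promote pyranone dehydration. The same mask leaves exactly one free phenol in 7, the oxygen of the former C18 ketone, and thereby fixes where the methyl ether will go.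

Step 4
Reactants: 7 methyl 15-(7-hydroxy-2,2-dimethyl-4-oxo-4H-benzo[d][1,3]dioxin-5-yl)pentadecanoate
Product: 8 methyl 15-(7-methoxy-2,2-dimethyl-4-oxo-4H-benzo[d][1,3]dioxin-5-yl)pentadecanoate
Conditions: MeI, K2CO3, acetone, 50 °C
Reagents that add atoms: iodomethane, CI
Why: Williamson ether synthesis on the only free phenol of 7; the other resorcylate oxygen is locked in the acetonide, so the position of O-methylation is fixed by structure, and neither ester is touched by K2CO3 in acetone.

Step 5
Reactants: 8 methyl 15-(7-methoxy-2,2-dimethyl-4-oxo-4H-benzo[d][1,3]dioxin-5-yl)pentadecanoate
Product: 10 15-(3-hydroxy-5-methoxyphenyl)pentadecanoic acid, via salicylic diacid 9 (not isolated)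
Conditions: KOH, H2O/DMSO, 80 °C; then HCl (aq.)/dioxane, pH 1, 90 °C
Reagents that add atoms: water, O; potassium hydroxide, [K+].[OH-] (source of the hydroxyl oxygen of the chain carboxylic acid)
Why: Hydroxide saponifies the chain methyl ester and opens the aryl ester of the benzodioxinone with release of acetone to give salicylate 9; on acidification and warming, ipso-protonation at the carboxyl-bearing carbon (ortho to OH and para to OMe) is followed by loss of CO2, the usual protodecarboxylation of a β-resorcylic acid. Aryl methyl ethers are inert to hydroxide at this temperature.

Step 6
Reactants: 10 15-(3-hydroxy-5-methoxyphenyl)pentadecanoic acid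
Product: 11 15-(5-methoxy-3,6-dioxocyclohexa-1,4-dien-1-yl)pentadecanoic acid
Conditions: (KSO3)2NO (2.5 equiv), KH2PO4/Na2HPO4 buffer (pH 7), H2O/acetone, 0 °C to rt; then dilute HCl to pH 3
Reagents that add atoms: dipotassium nitrosodisulfonate (KSO3)2NO, [K+].[K+].[O]N(S(=O)(=O)[O-])S(=O)(=O)[O-] (delivers the new carbonyl oxygen)
Why: Teuber oxidation: the nitroxyl radical abstracts the phenolic hydrogen, a second equivalent couples through oxygen at the free para carbon (between OMe and the chain) of the aryloxyl radical, and loss of HN(SO3K)2 should give the para-quinone, as expected for 3,5-disubstituted phenols with a free para position. The neutral buffer protects the methoxyquinone, and the carboxylate keeps the substrate in solution.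

## Compound list

1 | 2,2,6-trimethyl-4H-1,3-dioxin-4-one | CC1=CC(=O)OC(C)(C)O1 | starting material
2 | 2,2-dimethyl-6-(2-oxopropyl)-4H-1,3-dioxin-4-one | CC(=O)CC1=CC(=O)OC(C)(C)O1 | intermediate
3 | 16-methoxy-16-oxohexadecanoic acid | COC(=O)CCCCCCCCCCCCCCC(=O)O | starting material
4 | methyl 16-(1H-imidazol-1-yl)-16-oxohexadecanoate | COC(=O)CCCCCCCCCCCCCCC(=O)n1ccnc1 | intermediate
5 | methyl 19-(2,2-dimethyl-4-oxo-4H-1,3-dioxin-6-yl)-16,18-dioxononadecanoate | COC(=O)CCCCCCCCCCCCCCC(=O)CC(=O)CC1=CC(=O)OC(C)(C)O1 | intermediate
6 | methyl 15-(5-hydroxy-2,2-dimethyl-4,7-dioxo-5,6,7,8-tetrahydro-4H-benzo[d][1,3]dioxin-5-yl)pentadecanoate (racemic) | COC(=O)CCCCCCCCCCCCCCC1(O)CC(=O)CC2=C1C(=O)OC(C)(C)O2 | intermediate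
7 | methyl 15-(7-hydroxy-2,2-dimethyl-4-oxo-4H-benzo[d][1,3]dioxin-5-yl)pentadecanoate | COC(=O)CCCCCCCCCCCCCCc1cc(O)cc2OC(C)(C)OC(=O)c12 | intermediate
8 | methyl 15-(7-methoxy-2,2-dimethyl-4-oxo-4H-benzo[d][1,3]dioxin-5-yl)pentadecanoate | COC(=O)CCCCCCCCCCCCCCc1cc(OC)cc2OC(C)(C)OC(=O)c12 | intermediate
9 | 2-(14-carboxytetradecyl)-6-hydroxy-4-methoxybenzoic acid | OC(=O)CCCCCCCCCCCCCCc1cc(OC)cc(O)c1C(=O)O | intermediate
10 | 15-(3-hydroxy-5-methoxyphenyl)pentadecanoic acid | COc1cc(O)cc(CCCCCCCCCCCCCCC(=O)O)c1 | intermediate
11 | 15-(5-methoxy-3,6-dioxocyclohexa-1,4-dien-1-yl)pentadecanoic acid | COC1=CC(=O)C=C(CCCCCCCCCCCCCCC(=O)O)C1=O | target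

## Step count and least certain steps

Total step count: 6. Longest linear sequence: 6 steps (1 to 11); 3 enters at step 2.

Step 3 (key step). The tricarbonyl chain of 5 may close through oxygen and dehydrate to a 4-pyranone, or the aldol may stall or revert at the stage of 6 because the dioxinone carbon is too weak a nucleophile under amine base. The fallback sets out from 5 and comes back at 9, and so at 10.
- 5 is heated in toluene with methanol at 110 °C. Retro-[4+2] loss of acetone gives an acylketene, which methanol traps as the open-chain tetraketide dimethyl 3,5,7-trioxodocosanedioate F1.
- F1 now has a true β-keto ester nucleophile at C2. It is cyclised and aromatised with Cs2CO3 in methanol followed by HCl in methanol to methyl 2,4-dihydroxy-6-(15-methoxy-15-oxopentadecyl)benzoate F2.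
- One equivalent of MeI with K2CO3 in acetone should methylate only the 4-hydroxyl, because the 2-hydroxyl is held in a hydrogen bond to the ester. This gives methyl 2-hydroxy-4-methoxy-6-(15-methoxy-15-oxopentadecyl)benzoate F3.
- Saponification of F3 with KOH in H2O/DMSO gives 9, which is decarboxylated to 10 as in step 5.

The approach changes in two ways: the ring is closed on a free β-keto ester after ketene trapping, and the two phenols are told apart by chelation rather than by the acetonide.

Step 2. The dianion may be acylated on oxygen, may be quenched by proton transfer from liberated imidazole or from the diketone product, or may attack the distal methyl ester of 4. The fallback sets out from 3 and comes back at 5, replacing the Claisen acylation by an aldol addition and oxidation.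
- The carboxylic acid of 3 is reduced chemoselectively with BH3·THF to methyl 16-hydroxyhexadecanoate F4.
- Dess–Martin periodinane oxidises F4 to methyl 16-oxohexadecanoate F5.
- Addition of the dianion of 2 to F5 at −78 °C gives racemic methyl 19-(2,2-dimethyl-4-oxo-4H-1,3-dioxin-6-yl)-16-hydroxy-18-oxononadecanoate F6.
- A second Dess–Martin oxidation of F6 gives 5.

An aldehyde cannot be acylated on oxygen, and the aldol adduct has no strongly acidic proton to quench the dianion.

Step 6. The second nitroxyl radical may attack an ortho carbon and lead into ortho-quinone chemistry, conversion may be slow if the fatty carboxylate aggregates in water, and the product may suffer conjugate addition of water if the pH drifts upward. The fallback sets out from 10 and comes back at 11, using a two-electron oxidative dearomatisation in place of the radical oxidation. PhI(OAc)2 (2 equiv) in methanol should place two methoxy groups on the para carbon to give the quinone monoketal 15-(5,6,6-trimethoxy-3-oxocyclohexa-1,4-dien-1-yl)pentadecanoic acid F7. Mild aqueous acid (oxalic acid, THF/H2O) then hydrolyses the ketal of F7 to 11.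

Step 1. The dienolate may be acylated on oxygen or twice, and proton exchange between the dienolate and the more acidic product may limit conversion. The fallback sets out from 1 and comes back at 2. Vinylogous aldol addition of the lithium dienolate of 1 to acetaldehyde at −78 °C gives racemic 6-(2-hydroxypropyl)-2,2-dimethyl-4H-1,3-dioxin-4-one F8, which Dess–Martin periodinane oxidises to 2.

## Further compounds

F1 | step 3 | dimethyl 3,5,7-trioxodocosanedioate | COC(=O)CC(=O)CC(=O)CC(=O)CCCCCCCCCCCCCCC(=O)OC
F2 | step 3 | methyl 2,4-dihydroxy-6-(15-methoxy-15-oxopentadecyl)benzoate | COC(=O)CCCCCCCCCCCCCCc1cc(O)cc(O)c1C(=O)OC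
F3 | step 3 | methyl 2-hydroxy-4-methoxy-6-(15-methoxy-15-oxopentadecyl)benzoate | COC(=O)CCCCCCCCCCCCCCc1cc(OC)cc(O)c1C(=O)OC
F4 | step 2 | methyl 16-hydroxyhexadecanoate | COC(=O)CCCCCCCCCCCCCCCO
F5 | step 2 | methyl 16-oxohexadecanoate | COC(=O)CCCCCCCCCCCCCCC=O
F6 | step 2 | methyl 19-(2,2-dimethyl-4-oxo-4H-1,3-dioxin-6-yl)-16-hydroxy-18-oxononadecanoate (racemic) | COC(=O)CCCCCCCCCCCCCCC(O)CC(=O)CC1=CC(=O)OC(C)(C)O1
F7 | step 6 | 15-(5,6,6-trimethoxy-3-oxocyclohexa-1,4-dien-1-yl)pentadecanoic acid | COC1=CC(=O)C=C(CCCCCCCCCCCCCCC(=O)O)C1(OC)OC
F8 | step 1 | 6-(2-hydroxypropyl)-2,2-dimethyl-4H-1,3-dioxin-4-one (racemic) | CC(O)CC1=CC(=O)OC(C)(C)O1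
A1 | alternative 1 | 3,5-dimethoxybenzaldehyde | COc1cc(C=O)cc(OC)c1
A2 | alternative 1 | (13-carboxytridecyl)triphenylphosphonium bromide | [Br-].OC(=O)CCCCCCCCCCCCC[P+](c1ccccc1)(c1ccccc1)c1ccccc1
A3 | alternative 1 | 15-(3,5-dimethoxyphenyl)pentadecanoic acid | COc1cc(CCCCCCCCCCCCCCC(=O)O)cc(OC)c1
A4 | alternative 2 | 2-methoxy-1,4-benzoquinone | COC1=CC(=O)C=CC1=O
A5 | alternative 2 | hexadecanedioic acid | OC(=O)CCCCCCCCCCCCCCC(=O)O
A6 | alternative 2 | 15-(4-methoxy-3,6-dioxocyclohexa-1,4-dien-1-yl)pentadecanoic acid | COC1=CC(=O)C(CCCCCCCCCCCCCCC(=O)O)=CC1=O
A7 | alternative 3 | 3-methoxycyclobut-3-ene-1,2-dione | COC1=CC(=O)C1=O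
A8 | alternative 3 | methyl heptadec-16-ynoate | COC(=O)CCCCCCCCCCCCCCC#C
A9 | alternative 3 | methyl 17-(1-hydroxy-2-methoxy-4-oxocyclobut-2-en-1-yl)heptadec-16-ynoate (racemic) | COC(=O)CCCCCCCCCCCCCCC#CC1(O)C(=O)C=C1OC
A10 | alternative 3 | methyl 15-(4-methoxy-3,6-dioxocyclohexa-1,4-dien-1-yl)pentadecanoate | COC1=CC(=O)C(CCCCCCCCCCCCCCC(=O)OC)=CC1=O
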